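**Plan**

- Numbering: pinane part C1–C7 (C1 and C5 bridgeheads, C2 spiro carbon, C6 the CMe2 bridge, C7 the CH2 bridge); chroman part primed. The retrosynthesis cuts, in this order: C8'–CHO; O1'–C2 and C3'–C4' of the dihydropyran (o-quinone methide plus exocyclic alkene); C2=CH2; then C2–C3 and C4–C5 of the bicyclo[3.1.1]heptane.
- Enabling feature: C3H2–C4H2 is an unsubstituted two-carbon bridge between C2 (a carbonyl carbon once the spiro ether is traced back to the ketone) and the cyclobutane methine C5. A C5 radical, methyl acrylate and an ester on C1 can therefore close the ring C1–C2–C3–C4–C5–C6 in one radical–polar crossover (4+2) annulation; the acrylate ester is later lost as CO2.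
- Forward ring order: 2,2-dimethylcyclobutane (from verbenone by excision of C3/C4), then the six-membered carbocycle of the pinane (key step), then the dihydropyran ring on a separately made acylphloroglucinol, then the formyl group.
- Stereochemistry: C1 is carried over from (1R,5R)-verbenone. C5 is re-formed from a planar radical and fixed by the cis-only ring closure. Spiro C2 comes from attack of the quinone methide on the alkene face remote from the CMe2 bridge. Introducing the formyl group last leaves the para-oxygen as the only unchelated phenol for ring closure.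

Key step: step 4

Remark: (1R,5R)-(+)-verbenone is assumed purchasable and serves only as the enantiopure source of the cis-1,3-disubstituted 2,2-dimethylcyclobutane; C1, C2, C5, C6 and C7 of the target are the atoms with the same numbers in verbenone.

**Route**

Step 1
Reactants: 1 (1R,5R)-(+)-verbenone, (1R,5R)-4,6,6-trimethylbicyclo[3.1.1]hept-3-en-2-one
Product: 2 (1R,3S)-3-acetyl-2,2-dimethylcyclobutane-1-carboxylic acid (cis-pinononic acid)
Conditions: RuCl3·xH2O (2 mol%), NaIO4 (4.1 equiv), CCl4/MeCN/H2O, rt
Reagents that add atoms: sodium periodate, [Na+].[O-]I(=O)(=O)=O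
Why: Ruthenium tetroxide formed in situ cleaves the C3=C4 enone double bond (oxidative alkene cleavage), the α-keto acid at C2–C3 loses C3 as CO2, and the two cyclobutane stereocentres are not touched, so the cis keto acid should result.

Step 2
Reactants: 2 (1R,3S)-3-acetyl-2,2-dimethylcyclobutane-1-carboxylic acid
Product: 3 methyl (1R,3S)-3-acetyl-2,2-dimethylcyclobutane-1-carboxylate
Conditions: MeI, KHCO3, DMF, rt
Reagents that add atoms: iodomethane, CI
Why: SN2 O-alkylation of the carboxylate with iodomethane, with hydrogencarbonate as a base too weak to epimerise the centre next to the ketone.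

Step 3
Reactants: 3 methyl (1R,3S)-3-acetyl-2,2-dimethylcyclobutane-1-carboxylate
Product: 4 (1S,3R)-3-(methoxycarbonyl)-2,2-dimethylcyclobutane-1-carboxylic acid
Conditions: Br2 (3.2 equiv), aq. NaOH, 1,4-dioxane, 0 °C; then aq. HCl
Reagents that add atoms: sodium hydroxide, [Na+].[OH-]
Why: Haloform reaction in which the methyl ketone is tribrominated and cleaved by hydroxide while the hindered methyl ester next to the quaternary carbon should survive the cold hypobromite; any epimerisation at the new carboxyl-bearing carbon would be harmless because that centre becomes a radical in step 4.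

Step 4
Reactants: 4 (1S,3R)-3-(methoxycarbonyl)-2,2-dimethylcyclobutane-1-carboxylic acid; 5 methyl acrylate
Product: 7 methyl (1R,5R)-6,6-dimethyl-2-oxobicyclo[3.1.1]heptane-3-carboxylate (C3 epimers and enol), via cis diester 6 (not isolated)
Conditions: CsOH·H2O (1.0 equiv, salt dried), 5 (1.5 equiv), Ir[dF(CF3)ppy]2(dtbbpy)PF6 (1 mol%), dry degassed DMSO, 450 nm LEDs, rt; AcOH quench
Reagents that add atoms: none
Why: Proposed new method: the excited trivalent iridium photocatalyst oxidises the caesium carboxylate, loss of CO2 leaves a planar cyclobutyl radical at C5 that adds to methyl acrylate (C4–C5 bond), and the divalent iridium state reduces the resulting α-ester radical to an ester enolate that attacks the cis ring ester (C3–C2 bond) and expels methoxide, while any enolate that is protonated first (diester 6) is returned by that methoxide until all negative charge rests in the stabilised β-keto ester enolate of 7. The closest known reaction types are the photoredox decarboxylative Giese addition, radical addition–polar cyclisation cascades of carboxylates and the Dieckmann condensation; new is that the carboxylate charge itself is relayed to drive the Claisen closure, so that no external base is needed. The ring closed is the six-membered carbocycle C1–C2–C3–C4–C5–C6 of the bicyclo[3.1.1]heptane, by 6-exo-trig acyl substitution of C3 on the ester carbonyl C2 across the cis-1,3 positions of the cyclobutane. C1 keeps the configuration it had in verbenone, C5 is re-formed from the planar radical and ends as the second bridgehead because only the adduct with the side chain cis to the ester can close, and C3 is an enolisable centre that is removed in step 5. The step needs cis-selective radical addition, expected to be modest from pseudo-equatorial approach on the puckered ring (the trans adduct stays open-chain and is separated), and it needs C1 not to epimerise, which the absence of added base and an acetic acid quench directly after irradiation should secure. The other Dieckmann mode (C1 enolate on the side-chain ester) would give a β-keto ester without an acidic hydrogen and is reversed under the relay conditions.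

Step 5
Reactants: 7 methyl (1R,5R)-6,6-dimethyl-2-oxobicyclo[3.1.1]heptane-3-carboxylate
Product: 8 (1R,5S)-6,6-dimethylbicyclo[3.1.1]heptan-2-one ((+)-nopinone)
Conditions: LiCl, DMSO, H2O (2 equiv), 150 °C
Reagents that add atoms: none
Why: Krapcho dealkoxycarbonylation, in which chloride demethylates the β-keto ester and the carboxylate loses CO2 through the enolate, removes the activating ester from C3 without a base that could open the strained ring by retro-Claisen cleavage and leaves both bridgeheads unaffected.

Step 6
Reactants: 8 (1R,5S)-6,6-dimethylbicyclo[3.1.1]heptan-2-one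
Product: 9 (1S,5S)-6,6-dimethyl-2-methylidenebicyclo[3.1.1]heptane ((−)-β-pinene)
Conditions: Ph3PCH3Br, KOtBu, THF, 0 °C to reflux
Reagents that add atoms: methyltriphenylphosphonium bromide, C[P+](c1ccccc1)(c1ccccc1)c1ccccc1.[Br-]
Why: Wittig methylenation of the ketone with the non-stabilised ylide should give the exocyclic alkene without forming or disturbing a stereocentre.

Step 7
Reactants: 10 phloroglucinol (benzene-1,3,5-triol); 11 3-methylbutanenitrile
Product: 12 3-methyl-1-(2,4,6-trihydroxyphenyl)butan-1-one
Conditions: HCl (gas), ZnCl2 (cat.), Et2O, 0 °C; then H2O, 100 °C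
Reagents that add atoms: water, O
Why: Houben–Hoesch acylation, in which the nitrilium ion attacks the very electron-rich ring once, the ketiminium salt precipitates and so blocks a second acylation, and hydrolysis gives the aryl ketone.

Step 8
Reactants: 12 3-methyl-1-(2,4,6-trihydroxyphenyl)butan-1-one
Product: 13 3-methyl-1-[2,4,6-trihydroxy-3-(morpholin-4-ylmethyl)phenyl]butan-1-one
Conditions: morpholine (1.0 equiv), aq. CH2O (1.0 equiv), EtOH, 0 °C to rt
Reagents that add atoms: formaldehyde, C=O; morpholine, C1COCCN1
Why: Mannich reaction at one of the two equivalent free ring positions, where one equivalent of iminium ion and precipitation of the zwitterionic mono-adduct should limit double aminomethylation.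

Step 9
Reactants: 9 (1S,5S)-6,6-dimethyl-2-methylidenebicyclo[3.1.1]heptane; 13 3-methyl-1-[2,4,6-trihydroxy-3-(morpholin-4-ylmethyl)phenyl]butan-1-one
Product: 15 1-[(1R,2R,5S)-5',7'-dihydroxy-6,6-dimethyl-3',4'-dihydrospiro[bicyclo[3.1.1]heptane-2,2'-chromen]-6'-yl]-3-methylbutan-1-one, via o-quinone methide 14 (not isolated)
Conditions: 13 (2 equiv, added in portions), 1,4-dioxane, 100 °C, sealed tube
Reagents that add atoms: none
Why: Thermal loss of morpholine through the para-phenol, the only hydroxyl not locked in a hydrogen bond to the ketone, should give o-quinone methide 14, which undergoes an inverse-electron-demand hetero-Diels–Alder reaction with the exocyclic alkene of 9 in which the methide carbon bonds to the CH2 terminus and the oxygen to C2 from the face remote from the CMe2 bridge, setting the spiro centre as 2R with the para-oxygen in the ring.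

Step 10
Reactants: 15 1-[(1R,2R,5S)-5',7'-dihydroxy-6,6-dimethyl-3',4'-dihydrospiro[bicyclo[3.1.1]heptane-2,2'-chromen]-6'-yl]-3-methylbutan-1-one
Product: 16 euglobal G3, (1R,2R,5S)-5',7'-dihydroxy-6,6-dimethyl-6'-(3-methylbutanoyl)-3',4'-dihydrospiro[bicyclo[3.1.1]heptane-2,2'-chromene]-8'-carbaldehyde
Conditions: Cl2CHOMe, TiCl4 (3 equiv), CH2Cl2, −20 °C to 0 °C; then H2O
Reagents that add atoms: dichloromethyl methyl ether, COC(Cl)Cl; water, O
Why: Rieche formylation, in which the titanium phenoxide directs the chloro(methoxy)methyl cation to C8', the only unsubstituted ring position, and hydrolysis gives the aldehyde, should leave the stereocentres intact provided the low temperature keeps the tertiary spiro ether from ionising.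

**Compound list**

1 | (1R,5R)-(+)-verbenone, (1R,5R)-4,6,6-trimethylbicyclo[3.1.1]hept-3-en-2-one | O=C1C=C(C)[C@H]2C[C@@H]1C2(C)C | starting material
2 | (1R,3S)-3-acetyl-2,2-dimethylcyclobutane-1-carboxylic acid | CC(=O)[C@H]1C[C@@H](C(=O)O)C1(C)C | intermediate
3 | methyl (1R,3S)-3-acetyl-2,2-dimethylcyclobutane-1-carboxylate | CC(=O)[C@H]1C[C@@H](C(=O)OC)C1(C)C | intermediate
4 | (1S,3R)-3-(methoxycarbonyl)-2,2-dimethylcyclobutane-1-carboxylic acid | OC(=O)[C@H]1C[C@@H](C(=O)OC)C1(C)C | intermediate
5 | methyl acrylate | C=CC(=O)OC | starting material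
6 | methyl (1R,3S)-3-(3-methoxy-3-oxopropyl)-2,2-dimethylcyclobutane-1-carboxylate (cis diester, not isolated) | COC(=O)CC[C@H]1C[C@@H](C(=O)OC)C1(C)C | intermediate
7 | methyl (1R,5R)-6,6-dimethyl-2-oxobicyclo[3.1.1]heptane-3-carboxylate (C3 epimers and enol) | O=C1C(C(=O)OC)C[C@H]2C[C@@H]1C2(C)C | intermediate
8 | (1R,5S)-6,6-dimethylbicyclo[3.1.1]heptan-2-one | O=C1CC[C@H]2C[C@@H]1C2(C)C | intermediate
9 | (1S,5S)-6,6-dimethyl-2-methylidenebicyclo[3.1.1]heptane | C=C1CC[C@H]2C[C@@H]1C2(C)C | intermediate
10 | phloroglucinol (benzene-1,3,5-triol) | Oc1cc(O)cc(O)c1 | starting material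
11 | 3-methylbutanenitrile | CC(C)CC#N | starting material
12 | 3-methyl-1-(2,4,6-trihydroxyphenyl)butan-1-one | CC(C)CC(=O)c1c(O)cc(O)cc1O | intermediate
13 | 3-methyl-1-[2,4,6-trihydroxy-3-(morpholin-4-ylmethyl)phenyl]butan-1-one | CC(C)CC(=O)c1c(O)cc(O)c(CN2CCOCC2)c1O | intermediate
14 | 3,5-dihydroxy-4-(3-methylbutanoyl)-6-methylidenecyclohexa-2,4-dien-1-one (o-quinone methide, not isolated) | C=C1C(=O)C=C(O)C(C(=O)CC(C)C)=C1O | intermediate
15 | 1-[(1R,2R,5S)-5',7'-dihydroxy-6,6-dimethyl-3',4'-dihydrospiro[bicyclo[3.1.1]heptane-2,2'-chromen]-6'-yl]-3-methylbutan-1-one | CC(C)CC(=O)c1c(O)cc2c(c1O)CC[C@@]1(CC[C@H]3C[C@@H]1C3(C)C)O2 | intermediate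
16 | euglobal G3, (1R,2R,5S)-5',7'-dihydroxy-6,6-dimethyl-6'-(3-methylbutanoyl)-3',4'-dihydrospiro[bicyclo[3.1.1]heptane-2,2'-chromene]-8'-carbaldehyde | CC(C)CC(=O)c1c(O)c(C=O)c2c(c1O)CC[C@@]1(CC[C@H]3C[C@@H]1C3(C)C)O2 | target

**Step count and risks**

Total step count: 10. Longest linear sequence: 8 steps (steps 1 to 6, then 9 and 10); the arene branch (steps 7 and 8) joins at step 9.

Steps most likely to fail:

1. Step 4 (the labelled step). The enolate may be protonated or add to excess acrylate faster than it closes the ring. The radical may add mainly trans to the ester. Relayed methoxide may epimerise C1 of the trans adduct and so lower the enantiopurity. The fallback uses known chemistry, sets out from 4 and comes back to the route at 8. Photoredox decarboxylative Giese addition of 4 to phenyl vinyl sulfone under phosphate-buffered conditions (same iridium photocatalyst, K2HPO4, DMF, 450 nm) should give, after chromatographic removal of the trans isomer, methyl (1R,3R)-2,2-dimethyl-3-[2-(phenylsulfonyl)ethyl]cyclobutane-1-carboxylate F1. Lithium diisopropylamide (2.2 equiv, THF, −78 °C to 0 °C) should then close the ring by intramolecular acylation of the α-sulfonyl carbanion to (1R,5R)-6,6-dimethyl-3-(phenylsulfonyl)bicyclo[3.1.1]heptan-2-one F2. Reductive desulfonylation (aluminium amalgam in wet THF, or SmI2) should give 8.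

2. Step 9. Ring closure may occur through a chelated ortho-oxygen instead of the para-oxygen, the quinone methide may oligomerise, or the cycloaddition may take place on the hindered alkene face. The fallback sets out from 12 (with 9 as before) and comes back at 15; it blocks the two chelated phenols so that only the para-oxygen can close the ring. Silylation of the unchelated para-hydroxyl (TBSCl, imidazole, DMF, 0 °C) should give 1-[4-(tert-butyldimethylsilyloxy)-2,6-dihydroxyphenyl]-3-methylbutan-1-one F3. Protection of both chelated hydroxyls (MOMCl, i-Pr2NEt, CH2Cl2, 40 °C) should give 1-[4-(tert-butyldimethylsilyloxy)-2,6-bis(methoxymethoxy)phenyl]-3-methylbutan-1-one F4, and tetrabutylammonium fluoride (THF, 0 °C) should free the para-phenol as 1-[4-hydroxy-2,6-bis(methoxymethoxy)phenyl]-3-methylbutan-1-one F5. The Mannich reaction of step 8 should then give 1-[4-hydroxy-2,6-bis(methoxymethoxy)-3-(morpholin-4-ylmethyl)phenyl]-3-methylbutan-1-one F6. Heating F6 with 9 as in step 9 should pass through 3,5-bis(methoxymethoxy)-4-(3-methylbutanoyl)-6-methylidenecyclohexa-2,4-dien-1-one F7 to 1-[(1R,2R,5S)-5',7'-bis(methoxymethoxy)-6,6-dimethyl-3',4'-dihydrospiro[bicyclo[3.1.1]heptane-2,2'-chromen]-6'-yl]-3-methylbutan-1-one F8. Mild acid (catalytic HCl in MeOH, 40 °C) should remove both acetals and give 15.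

3. Step 10. The Lewis acid may ionise the tertiary C2–O bond, with skeletal rearrangement of the pinane unit, or chelation may stop the formylation short of completion. The fallback goes from 15 directly to 16 by a non-acidic, magnesium-phenoxide-mediated ortho-formylation (MgCl2, Et3N, paraformaldehyde, MeCN, reflux). There the phenoxide-bound formaldehyde hydroxymethylates C8' and a second formaldehyde oxidises the benzylic alcohol by hydride transfer. This fallback makes no compound outside the list (F0).

Further compounds
F1 | step 4 | methyl (1R,3R)-2,2-dimethyl-3-[2-(phenylsulfonyl)ethyl]cyclobutane-1-carboxylate | O=S(=O)(CC[C@H]1C[C@@H](C(=O)OC)C1(C)C)c1ccccc1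
F2 | step 4 | (1R,5R)-6,6-dimethyl-3-(phenylsulfonyl)bicyclo[3.1.1]heptan-2-one | O=C1C(S(=O)(=O)c2ccccc2)C[C@H]3C[C@@H]1C3(C)C
F3 | step 9 | 1-[4-(tert-butyldimethylsilyloxy)-2,6-dihydroxyphenyl]-3-methylbutan-1-one | CC(C)CC(=O)c1c(O)cc(O[Si](C)(C)C(C)(C)C)cc1O
F4 | step 9 | 1-[4-(tert-butyldimethylsilyloxy)-2,6-bis(methoxymethoxy)phenyl]-3-methylbutan-1-one | CC(C)CC(=O)c1c(OCOC)cc(O[Si](C)(C)C(C)(C)C)cc1OCOC
F5 | step 9 | 1-[4-hydroxy-2,6-bis(methoxymethoxy)phenyl]-3-methylbutan-1-one | CC(C)CC(=O)c1c(OCOC)cc(O)cc1OCOC
F6 | step 9 | 1-[4-hydroxy-2,6-bis(methoxymethoxy)-3-(morpholin-4-ylmethyl)phenyl]-3-methylbutan-1-one | CC(C)CC(=O)c1c(OCOC)cc(O)c(CN2CCOCC2)c1OCOC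
F7 | step 9 | 3,5-bis(methoxymethoxy)-4-(3-methylbutanoyl)-6-methylidenecyclohexa-2,4-dien-1-one | C=C1C(=O)C=C(OCOC)C(C(=O)CC(C)C)=C1OCOC
F8 | step 9 | 1-[(1R,2R,5S)-5',7'-bis(methoxymethoxy)-6,6-dimethyl-3',4'-dihydrospiro[bicyclo[3.1.1]heptane-2,2'-chromen]-6'-yl]-3-methylbutan-1-one | CC(C)CC(=O)c1c(OCOC)cc2c(c1OCOC)CC[C@@]1(CC[C@H]3C[C@@H]1C3(C)C)O2
F0 | step 10 | none | none
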